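**Retrosynthetic overview**
- Dryocrassin ABBA ⇒ the two outer CH2 bridges are cut last: methylenebis(butyrylphloroglucinol) + 2 acetylfilicinic acid + 2 formaldehyde.
- Methylenebis(butyrylphloroglucinol) ⇒ both benzene rings are built at once by a double Mg(OMe)2 Claisen recyclisation of a 3,3'-methylenebis[4-hydroxy-6-(2-oxopentyl)-2-pyrone]. The central CH2 is set at the pyrone stage, where only one carbon can react.
- Bis-pyrone ⇒ 6-(2-oxopentyl)pyrone + formaldehyde; that pyrone ⇒ triacetic acid lactone dianion + methyl butanoate.
- Acetylfilicinic acid ⇒ 2,4,6-trihydroxyacetophenone by dearomatising geminal C-dimethylation.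
- Ring order: both B (benzene) rings form together in step 2; the two A rings come from the arene ring of trihydroxyacetophenone (step 3) and are attached last (step 4).

Assumption: the target SMILES has no stereocentre and no stereogenic double bond (the molecule is achiral, drawn as one tautomer), so no stereocontrol is needed and none is claimed.

**Step 1**
Reactants: 1 4-hydroxy-6-methyl-2H-pyran-2-one (triacetic acid lactone); 2 methyl butanoate
Product: 3 4-hydroxy-6-(2-oxopentyl)-2H-pyran-2-one
Conditions: LDA (commercial solution, 3.1 equiv), THF, −78 → 0 °C; then 2 (1.1 equiv), −78 → 0 °C; 2 M HCl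
Reagents that add atoms: none
Why: The O,C-dianion of the pyrone reacts at its 6-CH2 carbanion with the ester (Claisen-type C-acylation of a dianion), and the third equivalent of base stores the product as its enolate so that it neither quenches the dianion nor adds a second time.

**Step 2**
Reactants: 3 4-hydroxy-6-(2-oxopentyl)-2H-pyran-2-one (2 equiv); 4 formaldehyde (1 equiv)
Product: 7 3,3'-methylenebis(2,4,6-trihydroxybutyrophenone), via methylene-bridged bis-pyrone 5 (not isolated), via ring-opened bis(triketo ester) 6 (not isolated)
Conditions: 4 (37% aq., 0.50 equiv per 3), MeOH, 23 → 60 °C, 3 h; volatiles stripped in the same flask (PhMe azeotrope); Mg(OMe)2 (8 equiv), MeOH, reflux, 16 h; 2 M HCl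
Reagents that add atoms: none
Why: Proposed new method: formaldehyde first joins two molecules of 3 at C3, the only strongly nucleophilic carbon of a 4-hydroxy-2-pyrone (Knoevenagel–Michael bridging as in dicoumarol formation, so no oligomers can form), and Mg(OMe)2 then opens each lactone to a Mg-chelated methyl 3,5,7-triketo ester whose C6 carbanion attacks the ester carbon (Claisen/Dieckmann-type cyclisation, loss of MeOH, tautomerisation to the arene), so both benzene rings form in the same operation; the bridge on C2 blocks the competing C2→C7 aldol (resorcylate) mode because that ring could not aromatise; the closest known reaction is the Mg(OMe)2 conversion of 6-(2-oxoalkyl)-4-hydroxy-2-pyrones (tetraacetic acid lactone type) into acylphloroglucinols, here run twice on a bridged substrate; no stereocentre is formed.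

**Step 3**
Reactants: 8 2,4,6-trihydroxyacetophenone
Product: 9 acetylfilicinic acid (2-acetyl-3,5-dihydroxy-6,6-dimethylcyclohexa-2,4-dien-1-one)
Conditions: MeI (2.5 equiv), NaOMe (3.0 equiv), MeOH, 0 → 23 °C, 16 h; 1 M HCl
Reagents that add atoms: iodomethane, CI
Why: The acylphloroglucinol phenolate is C-methylated twice at the same ring carbon (dearomatising geminal C-alkylation, the classical filicinic acid preparation), and the resulting β-triketone anion is too stabilised to be alkylated further.

**Step 4**
Reactants: 7 3,3'-methylenebis(2,4,6-trihydroxybutyrophenone); 9 acetylfilicinic acid (4 equiv, 2 incorporated); 4 formaldehyde (3 equiv, 2 incorporated)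
Product: 10 Dryocrassin ABBA
Conditions: 9 (4 equiv), 0.25 M aq. NaOH, 0 °C; 4 (37% aq., 3 equiv) added dropwise, 20 min; 2 M HCl to pH 2; chromatography
Reagents that add atoms: none
Why: Formaldehyde condenses with the ring CH of 9 to a 4-methylene triketone (quinone-methide-type acceptor) that is trapped by the single free ring carbon of each half of 7 (Knoevenagel–Michael methylene bridging of acylphloroglucinols), and since 7 has exactly two such carbons the excess of 9 and 4 can end only as the separable homodimer albaspidin AA; no stereocentre is formed.

**Compound list**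
1 | 4-hydroxy-6-methyl-2H-pyran-2-one (triacetic acid lactone) | CC1=CC(O)=CC(=O)O1 | starting material
2 | methyl butanoate | CCCC(=O)OC | starting material
3 | 4-hydroxy-6-(2-oxopentyl)-2H-pyran-2-one | CCCC(=O)CC1=CC(O)=CC(=O)O1 | intermediate
4 | formaldehyde (37% aqueous solution) | C=O | starting material
5 | 3,3'-methylenebis[4-hydroxy-6-(2-oxopentyl)-2H-pyran-2-one] | CCCC(=O)CC1=CC(O)=C(CC2=C(O)C=C(CC(=O)CCC)OC2=O)C(=O)O1 | intermediate
6 | dimethyl 2,4-bis(3,5-dioxooctanoyl)pentanedioate (present as Mg enolate; the two α-CH centres are epimerisable and undefined) | COC(=O)C(CC(C(=O)OC)C(=O)CC(=O)CC(=O)CCC)C(=O)CC(=O)CC(=O)CCC | intermediate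
7 | 3,3'-methylenebis(2,4,6-trihydroxybutyrophenone) | CCCC(=O)c1c(O)cc(O)c(Cc2c(O)cc(O)c(C(=O)CCC)c2O)c1O | intermediate
8 | 2,4,6-trihydroxyacetophenone | CC(=O)c1c(O)cc(O)cc1O | starting material
9 | acetylfilicinic acid (2-acetyl-3,5-dihydroxy-6,6-dimethylcyclohexa-2,4-dien-1-one, drawn as the tautomer used in the target) | CC(=O)C1=C(O)C=C(O)C(C)(C)C1=O | intermediate
10 | Dryocrassin ABBA (achiral) | CCCC(=O)c1c(O)c(CC2=C(O)C(C)(C)C(=O)C(C(C)=O)=C2O)c(O)c(Cc2c(O)c(CC3=C(O)C(C)(C)C(=O)C(C(C)=O)=C3O)c(O)c(C(=O)CCC)c2O)c1O | target

**Step count**
Total steps: 4. Longest linear sequence: 3 (steps 1, 2, 4); step 3 is a one-step side branch.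

**Steps most likely to fail, with fallbacks**

Step 2 is the riskiest. The bridge may fragment by retro-Michael reaction under Mg(OMe)2, or only one of the two rings may close. The fallback sets out from 3 and runs the same Mg(OMe)2 Claisen recyclisation on the monomer, which is the known single-ring case. This gives 2,4,6-trihydroxybutyrophenone F1. F1, used in excess and recycled because it has two free ring carbons, is then bridged with 0.5 equiv formaldehyde in dilute aqueous NaOH at 0 °C. The route is rejoined at 7. This trades the double cyclisation for two single ones and a less selective bridging.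

Step 4 is next. Alkaline formaldehyde can scramble methylene bridges (retro-Michael exchange) and gives a statistical share of homodimer. The fallback sets out from 7 and makes the electrophile on the aryl partner instead. A Mannich reaction with dimethylamine and formaldehyde in EtOH gives 3,3'-methylenebis[5-(dimethylaminomethyl)-2,4,6-trihydroxybutyrophenone] F2. Heating F2 with 9 (2.2 equiv) in dioxane at 100 °C expels dimethylamine through an ortho-quinone methide, which 9 traps at its ring CH. No free formaldehyde and no strong base are present, and the route is rejoined at 10.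

Step 1 is third. The pyrone dianion may deprotonate the enolisable ester instead of acylating. The fallback sets out from 1 and replaces the acylation by an aldol addition followed by oxidation. The dianion (LDA, 2.2 equiv, THF, −78 °C) is added to butanal, which is far more electrophilic than the ester. This gives racemic 4-hydroxy-6-(2-hydroxypentyl)-2H-pyran-2-one F3, whose carbinol centre is removed in the next operation. Oxidation of F3 with Dess–Martin periodinane in CH2Cl2 rejoins the route at 3.

**Further compounds**
F1 | step 2 | 2,4,6-trihydroxybutyrophenone (1-(2,4,6-trihydroxyphenyl)butan-1-one) | CCCC(=O)c1c(O)cc(O)cc1O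
F2 | step 4 | 3,3'-methylenebis[5-(dimethylaminomethyl)-2,4,6-trihydroxybutyrophenone] | CCCC(=O)c1c(O)c(CN(C)C)c(O)c(Cc2c(O)c(CN(C)C)c(O)c(C(=O)CCC)c2O)c1O
F3 | step 1 | 4-hydroxy-6-(2-hydroxypentyl)-2H-pyran-2-one (racemic) | CCCC(O)CC1=CC(O)=CC(=O)O1
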